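The data come from a simulation for an exercise, noise included.

The ash run at 2.5 min is where I start: 23.5 mM of Prd stands there, which is 9.40 % of the Sub charged, and the scatter is 4.26 % of that reading.

| setting | ash | maple | elm | larch | alder |
|---|---|---|---|---|---|
| Sub | 250 mM | 380 mM | 250 mM | 250 mM | 50.0 mM |
| Rgt | 250 mM | 250 mM | 120 mM | 250 mM | 50.0 mM |
| Prd |  |  |  | 120 mM |  |
| time |  |  |  |  | 17 min |

- ash run (time / min: [Prd] / mM): 0.68: 6.8; 1.3: 12.2; 2.5: 23.5; 4.7: 42.9; 8.9: 66.9; 17: 94.3
- maple run (time / min: [Prd] / mM): 0.68: 9.9; 1.3: 17.8; 2.5: 32.8; 4.7: 54.5; 8.9: 84.9; 17: 115.7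
- elm run (time / min: [Prd] / mM): 0.68: 4.0; 1.3: 7.6; 2.5: 13.4; 4.7: 22.1; 8.9: 35.9; 17: 51.6
- larch run (time / min: [Prd] / mM): 0.68: 125.8; 1.3: 133.6; 2.5: 144.8; 4.7: 162.7; 8.9: 186.7; 17: 213.4

(readings scatter by 1 mM)

1. reaction order in [Sub] at the outset, round the charge of the ash run, defined at two percent of the Sub turned into Prd (one fixed amount of Prd, the same in the runs compared)
2. reaction order in [Rgt] at the outset, round the charge of the ash run, defined at two percent of the Sub turned into Prd
3. Prd in the alder run at 17 min, as a share of the Sub charged

- Overall: Sub + Rgt -> Prd.
- Constant volume, constant temperature.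
- A reading of a species includes what of it is bound.
- "The second partner" is Rgt.
- An order is taken over about fifteen percent of the charge, up and down.

What is the zero of the scale? It is the plain bimolecular case, order one in Sub and one in Rgt. The ash run charges both equally, so both stand at the charge minus the Prd made, and the integrated law gives a bimolecular yardstick, the usual second-order rate constant: the Prd read divided by the time, the charge and the Sub left, 0.166 M⁻¹ min⁻¹.

Does Prd charged at the start disturb it? At the same time the larch run has made 24.8 mM beyond its 120 mM, against 23.5 mM in the ash run, a gap of about the scatter of one reading.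

And the orders? At that time the maple run gives 0.796 for Sub and the elm run 0.765 for Rgt, both lower than one. These are my estimates.

Where is that weak? The steps in charge are wide and rest on single readings: the scatter of the elm reading alone moves the Rgt order by 0.102.

What does the alder run give? The yardstick unchanged gives 12.4 %. But the two shortfalls from order one add up to 0.438, so a constant scaled to the alder charge, 5.00 times lower, gives 22.2 %.

Which one? Neither: that scaling stretches a power law far from where it was read, and in the ash run itself the yardstick at 17 min has sunk to 0.858 of its early value. I commit to the middle, 17.3 %.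

The forecast gives 0.87, 0.67 and 13 %, holding that “Curvature from saturation suggests the local Rgt order at the ash charge is a little lower”; its Rgt order is lower than mine, and, as a separate matter, its alder share is lower than mine, reckoned with “gradual loss of activity”.

The alder run gives 16.5 %, which lies above 12.4 % and below 22.2 %.

    Sub + Rgt ⇌ Prd + Byp (0.2736 M⁻¹ min⁻¹, 0.04374 M⁻¹ min⁻¹)
    Sub + Rgt ⇌ Sub.Rgt, settled at all times (1.120 M⁻¹)
    Rgt + Byp ⇌ Rgt.Byp, settled at all times (49.30 M⁻¹)

The orders at the outset come to 0.86 in Sub and 0.88 in Rgt. Their shortfalls from one add up to 0.259, and the yardstick scaled by that sum to the alder charge gives 17.6 % for the alder run. Unscaled, the yardstick puts a quarter of the Sub made in the larch run at 8.03 min, and the larch run reaches it at 8.15 min.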